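**Plan**

- Numbering of the target: C1 is the quinone carbonyl between methoxy-bearing C2 and side-chain-bearing C6, C4 is the other carbonyl, C1′ is the ring-bound CH2 and C2′ is the (R)-acetoxy carbon.
- Enabling feature: C5–C4–C3–C2–C1–C6–C1′–C2′ and the undecyl tail form one unbranched chain with oxygen on every second carbon (C4, C2, C2′; C6 was a ketone). With one extra carboxyl on C5, the carbocycle (ring A, the only ring) is a folded tetraketide of (R)-3-hydroxytetradecanoate.
- Cuts, in retrosynthetic order: the acetate and the C1 oxygen (phenol oxidation); a carboxyl restored on C5; ring bond C5–C6 (aldol aromatisation); chain bond C1–C6 (acylation of a triketide trianion by a C14 Weinreb amide); bond C1′–C2′ (acylation of Meldrum's acid by the C12 acid chloride).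
- Forward: the C14 unit is made first and joined to the C6 unit to give the linear C20 triketo ester. Ring A is then closed and aromatised, the ester carbon is removed after mono-O-methylation, and the phenol is oxidised to the quinone before the alcohol is unmasked and acetylated.
- Stereochemistry: the single stereocentre C2′ comes from Noyori hydrogenation of the β-keto ester with RuCl2[(R)-BINAP]; its C–O bond is never broken afterwards.

Key step: step 6

Remark: methyl 3,5-dioxohexanoate is taken as a purchasable reagent; it is otherwise available in one operation from dehydroacetic acid and Mg(OMe)2 in methanol.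

**Route**

Step 1
Reactants: 1 dodecanoyl chloride; 2 Meldrum's acid (2,2-dimethyl-1,3-dioxane-4,6-dione)
Product: 4 methyl 3-oxotetradecanoate, via acyl Meldrum's acid 3 (not isolated)
Conditions: pyridine (2 equiv), CH2Cl2, 0 °C to rt; then MeOH, reflux
Reagents that add atoms: methanol, CO
Why: Oikawa–Yonemitsu β-keto ester synthesis: pyridine-mediated C-acylation of Meldrum's acid by the acid chloride gives the enolised acyl derivative, which on heating in methanol opens through an acylketene and loses acetone and CO2 to leave the methyl β-keto ester.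

Step 2
Reactants: 4 methyl 3-oxotetradecanoate
Product: 5 methyl (3R)-3-hydroxytetradecanoate
Conditions: RuCl2[(R)-BINAP] (0.2 mol %), H2 (50 bar), MeOH, 50 °C
Reagents that add atoms: none
Why: Noyori asymmetric hydrogenation: the β-keto ester chelates divalent ruthenium through both carbonyls and the (R)-BINAP ligand lets hydride reach only one face of the ketone, which for 3-oxoalkanoates with an unbranched alkyl chain should set the (R) carbinol (C2′ of the target).

Step 3
Reactants: 5 methyl (3R)-3-hydroxytetradecanoate
Product: 6 methyl (3R)-3-(tert-butyldimethylsilyloxy)tetradecanoate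
Conditions: TBSCl (1.2 equiv), imidazole (2.5 equiv), DMF, rt
Reagents that add atoms: tert-butyldimethylsilyl chloride, CC(C)(C)[Si](C)(C)Cl
Why: Corey silylation (TBSCl–imidazole) of a secondary alcohol; the silyl ether keeps the hydroxyl from forming hemiketals with the ketones to come and tolerates the polyanion and alkaline steps.

Step 4
Reactants: 6 methyl (3R)-3-(tert-butyldimethylsilyloxy)tetradecanoate
Product: 7 (3R)-3-(tert-butyldimethylsilyloxy)-N-methoxy-N-methyltetradecanamide
Conditions: MeNH(OMe)·HCl (2 equiv), i-PrMgCl (4 equiv), THF, −20 to 0 °C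
Reagents that add atoms: N,O-dimethylhydroxylamine hydrochloride, CNOC.Cl
Why: Weinreb amide formation by aminolysis of the ester with the chloromagnesium amide generated from the amine hydrochloride and i-PrMgCl; the reagent is too weakly basic at −20 °C to eliminate the β-silyloxy group and the stereocentre is not involved.

Step 5
Reactants: 7 (3R)-3-(tert-butyldimethylsilyloxy)-N-methoxy-N-methyltetradecanamide; 8 methyl 3,5-dioxohexanoate
Product: 10 methyl (9R)-9-(tert-butyldimethylsilyloxy)-3,5,7-trioxoicosanoate, via trilithio methyl 3,5-dioxohexanoate 9 (not isolated)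
Conditions: 8 (2 equiv), LiN(i-Pr)2 (6.2 equiv), THF, −78 to 0 °C; then 7, −78 to −20 °C; AcOH, −78 °C
Reagents that add atoms: none
Why: Terminal C-acylation of a tricarbonyl polyanion (Harris-type polyketide chain extension): the last-formed C6 carbanion of 9 is the most basic and most nucleophilic site, the chelated Weinreb adduct stops at single addition and releases the new ketone only on the acid quench, and the excess of 9 outruns enolisation of the amide.

Step 6
Reactants: 10 methyl (9R)-9-(tert-butyldimethylsilyloxy)-3,5,7-trioxoicosanoate (crude, used at once)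
Product: 12 methyl 2,4-dihydroxy-6-[(2R)-2-(tert-butyldimethylsilyloxy)tridecyl]benzoate, via cyclic aldol carbinol 11 (not isolated)
Conditions: K2CO3 (0.3 equiv), MeOH, 0 °C to rt; pH 5 phosphate work-up
Reagents that add atoms: none
Why: Carbonate converts the triketo ester to its monoanion, in which the C2 methylene flanked by ester and ketone is the carbanion that can reach the un-enolised C7 ketone; its addition forms the C2–C7 bond (ring bond C5–C6 of the target) in a 6-exo-trig aldol (enolendo with respect to the C3 enolate, allowed for six-membered rings) and gives carbinol 11. E1cB loss of water and enolisation of the C3 and C5 ketones then drive the system irreversibly to the benzene ring, ring A, the only ring of the target. The closest known reaction type is the base-mediated aldol aromatisation of 3,5,7-triketo esters to β-resorcylates, the laboratory counterpart of polyketide cyclisation. No stereocentre is created that survives: the two sp3 centres of 11 are erased on aromatisation and the silyloxy carbinol lies outside the reacting array. The step needs aldol closure to win over Claisen closure of C6 onto the ester (acylphloroglucinol), over lactonisation to a 4-hydroxy-2-pyrone and over β-elimination of silanolate; a weak, non-chelating base in sub-stoichiometric amount keeps the substrate as a monoanion with a free ketone electrophile, which is far more reactive than the ester, and the C8 protons are not acidic enough under carbonate to trigger elimination. Once the ring is aromatic the former C7 carbonyl is gone and elimination is no longer possible.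

Step 7
Reactants: 12 methyl 2,4-dihydroxy-6-[(2R)-2-(tert-butyldimethylsilyloxy)tridecyl]benzoate
Product: 13 methyl 2-hydroxy-4-methoxy-6-[(2R)-2-(tert-butyldimethylsilyloxy)tridecyl]benzoate
Conditions: MeI (1.1 equiv), K2CO3 (1.1 equiv), acetone, rt
Reagents that add atoms: iodomethane, CI
Why: Williamson O-methylation: the 2-hydroxyl is locked in a hydrogen bond to the ester carbonyl, so one equivalent of MeI with K2CO3 alkylates only the more acidic 4-hydroxyl (the oxygen that becomes the C2 methoxy group), and the ester thus prevents the double methylation that a free 5-alkylresorcinol would suffer.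

Step 8
Reactants: 13 methyl 2-hydroxy-4-methoxy-6-[(2R)-2-(tert-butyldimethylsilyloxy)tridecyl]benzoate
Product: 15 3-methoxy-5-[(2R)-2-(tert-butyldimethylsilyloxy)tridecyl]phenol, via carboxylic acid 14 (not isolated)
Conditions: KOH (10 equiv), MeOH–H2O (4:1), reflux; then 1 M HCl to pH 4, extraction; toluene, 100 °C
Reagents that add atoms: none
Why: Saponification followed by protodecarboxylation of a 2-hydroxy-4-alkoxybenzoic acid, whose ipso carbon is activated for protonation by the ortho-hydroxyl and para-methoxy groups (the reaction that converts olivetolate-type esters into 5-alkylresorcinols); a secondary TBS ether should tolerate aqueous methanolic KOH.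

Step 9
Reactants: 15 3-methoxy-5-[(2R)-2-(tert-butyldimethylsilyloxy)tridecyl]phenol
Product: 16 2-methoxy-6-[(2R)-2-(tert-butyldimethylsilyloxy)tridecyl]-1,4-benzoquinone
Conditions: (KSO3)2NO (3 equiv), KH2PO4, acetone–H2O, rt
Reagents that add atoms: potassium nitrosodisulfonate (Fremy's salt), [K+].[K+].[O]N(S(=O)(=O)[O-])S(=O)(=O)[O-]
Why: Teuber oxidation: the nitrosodisulfonate radical abstracts the phenolic hydrogen, a second equivalent couples at the free para position (between methoxy and alkyl) and loss of imidodisulfonate gives the 1,4-quinone, the known outcome for 3-methoxy-5-alkylphenols; the para position being open, ortho-quinone formation should stay minor.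

Step 10
Reactants: 16 2-methoxy-6-[(2R)-2-(tert-butyldimethylsilyloxy)tridecyl]-1,4-benzoquinone
Product: 17 2-[(2R)-2-hydroxytridecyl]-6-methoxy-1,4-benzoquinone
Conditions: HF (48% aq.), MeCN, 0 °C to rt
Reagents that add atoms: none
Why: Acidic fluoride desilylation (cleavage of the Si–O bond, so C2′ is untouched); aqueous HF in acetonitrile avoids the basic fluoride sources and nucleophiles that attack methoxyquinones.

Step 11
Reactants: 17 2-[(2R)-2-hydroxytridecyl]-6-methoxy-1,4-benzoquinone
Product: 18 (2R)-1-(5-methoxy-3,6-dioxocyclohexa-1,4-dien-1-yl)tridecan-2-yl acetate (CNP0137521.1)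
Conditions: Ac2O (2 equiv), pyridine (3 equiv), DMAP (5 mol %), CH2Cl2, 0 °C
Reagents that add atoms: acetic anhydride, CC(=O)OC(C)=O
Why: Acylation of a secondary alcohol with acetic anhydride and pyridine under DMAP catalysis; the C2′–O bond is not broken so the (R) configuration is retained, and low temperature with short contact time limits conjugate addition of the amines to the quinone.

**Compound list**

1 | dodecanoyl chloride | CCCCCCCCCCCC(Cl)=O | starting material
2 | Meldrum's acid (2,2-dimethyl-1,3-dioxane-4,6-dione) | CC1(C)OC(=O)CC(=O)O1 | starting material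
3 | 5-(1-hydroxydodecylidene)-2,2-dimethyl-1,3-dioxane-4,6-dione (acyl Meldrum's acid) | CCCCCCCCCCCC(O)=C1C(=O)OC(C)(C)OC1=O | intermediate
4 | methyl 3-oxotetradecanoate | CCCCCCCCCCCC(=O)CC(=O)OC | intermediate
5 | methyl (3R)-3-hydroxytetradecanoate | CCCCCCCCCCC[C@H](CC(=O)OC)O | intermediate
6 | methyl (3R)-3-(tert-butyldimethylsilyloxy)tetradecanoate | CCCCCCCCCCC[C@H](CC(=O)OC)O[Si](C)(C)C(C)(C)C | intermediate
7 | (3R)-3-(tert-butyldimethylsilyloxy)-N-methoxy-N-methyltetradecanamide | CCCCCCCCCCC[C@H](CC(=O)N(C)OC)O[Si](C)(C)C(C)(C)C | intermediate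
8 | methyl 3,5-dioxohexanoate | COC(=O)CC(=O)CC(C)=O | starting material
9 | trilithio methyl 3,5-dioxohexanoate (trianion at C2, C4 and C6) | [Li+].[Li+].[Li+].COC(=O)[CH-]C(=O)[CH-]C(=O)[CH2-] | intermediate
10 | methyl (9R)-9-(tert-butyldimethylsilyloxy)-3,5,7-trioxoicosanoate | CCCCCCCCCCC[C@H](CC(=O)CC(=O)CC(=O)CC(=O)OC)O[Si](C)(C)C(C)(C)C | intermediate
11 | methyl 2-hydroxy-2-[(2R)-2-(tert-butyldimethylsilyloxy)tridecyl]-4,6-dioxocyclohexane-1-carboxylate (ring stereocentres unassigned) | CCCCCCCCCCC[C@H](CC1(O)CC(=O)CC(=O)C1C(=O)OC)O[Si](C)(C)C(C)(C)C | intermediate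
12 | methyl 2,4-dihydroxy-6-[(2R)-2-(tert-butyldimethylsilyloxy)tridecyl]benzoate | CCCCCCCCCCC[C@H](Cc1cc(O)cc(O)c1C(=O)OC)O[Si](C)(C)C(C)(C)C | intermediate
13 | methyl 2-hydroxy-4-methoxy-6-[(2R)-2-(tert-butyldimethylsilyloxy)tridecyl]benzoate | CCCCCCCCCCC[C@H](Cc1cc(OC)cc(O)c1C(=O)OC)O[Si](C)(C)C(C)(C)C | intermediate
14 | 2-hydroxy-4-methoxy-6-[(2R)-2-(tert-butyldimethylsilyloxy)tridecyl]benzoic acid | CCCCCCCCCCC[C@H](Cc1cc(OC)cc(O)c1C(=O)O)O[Si](C)(C)C(C)(C)C | intermediate
15 | 3-methoxy-5-[(2R)-2-(tert-butyldimethylsilyloxy)tridecyl]phenol | CCCCCCCCCCC[C@H](Cc1cc(O)cc(OC)c1)O[Si](C)(C)C(C)(C)C | intermediate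
16 | 2-methoxy-6-[(2R)-2-(tert-butyldimethylsilyloxy)tridecyl]-1,4-benzoquinone | CCCCCCCCCCC[C@H](CC1=CC(=O)C=C(OC)C1=O)O[Si](C)(C)C(C)(C)C | intermediate
17 | 2-[(2R)-2-hydroxytridecyl]-6-methoxy-1,4-benzoquinone | CCCCCCCCCCC[C@H](CC1=CC(=O)C=C(OC)C1=O)O | intermediate
18 | (2R)-1-(5-methoxy-3,6-dioxocyclohexa-1,4-dien-1-yl)tridecan-2-yl acetate (CNP0137521.1) | CCCCCCCCCCC[C@H](CC1=CC(=O)C=C(OC)C1=O)OC(C)=O | target

**Step count**

Total steps: 11. Longest linear sequence: 11 steps (1 to 18); 8 enters at step 5 as a purchased reagent.

**Steps most likely to fail**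

1. Step 5. The very basic terminal carbanion may deprotonate the Weinreb amide instead of adding to it, which would be followed by β-elimination of silanolate; acylation may also stay incomplete, or the sensitive triketo ester may cyclise prematurely during work-up. Fallback, setting out from 6 and coming back at 10: the ester 6 is reduced with i-Bu2AlH in CH2Cl2 at −78 °C to (3R)-3-(tert-butyldimethylsilyloxy)tetradecanal F1. The aldehyde is added at −78 °C to trianion 9, where carbonyl addition is much faster than proton transfer, to give methyl (9R)-9-(tert-butyldimethylsilyloxy)-7-hydroxy-3,5-dioxoicosanoate F2 as a mixture of C7 epimers. Oxidation of the new carbinol with Dess–Martin periodinane in CH2Cl2 at 0 °C should then deliver triketo ester 10.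

2. Step 6. Ring closure may be diverted into Claisen attack on the ester or lactonisation to a pyrone, the silyloxy group may be eliminated through the C8 enolate, or the reaction may stall before dehydration. Fallback, setting out from 7 and coming back at 12: the carboxyl is carried as a dioxinone so that it cannot act as an electrophile. Commercial 2,2,6-trimethyl-4H-1,3-dioxin-4-one is γ-acetylated (LiN(SiMe3)2, THF, −78 °C, then acetyl chloride) to 2,2-dimethyl-6-(2-oxopropyl)-4H-1,3-dioxin-4-one F3. F3 is deprotonated twice with LiN(i-Pr)2 and acylated at its terminal methyl by amide 7 to give 6-[(6R)-6-(tert-butyldimethylsilyloxy)-2,4-dioxoheptadecyl]-2,2-dimethyl-4H-1,3-dioxin-4-one F4. Triethylamine in CH2Cl2 at rt then effects the same aldol and dehydration, with the dioxinone C5 as nucleophile, to give 7-hydroxy-2,2-dimethyl-5-[(2R)-2-(tert-butyldimethylsilyloxy)tridecyl]-4H-1,3-benzodioxin-4-one F5. Methanolysis of the acetonide with K2CO3 in MeOH should return resorcylate 12.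

3. Step 8. Hydrolysis of the doubly ortho-substituted, hydrogen-bonded ester may be incomplete, and the silyl ether may erode under prolonged hot alkali. Fallback, setting out from 13 and coming back at 15: the O–CH3 bond of the ester is cut instead of the acyl–oxygen bond. LiI in refluxing pyridine attacks the ester methyl in an SN2 dealkylation and gives the lithium carboxylate without hydroxide. Acidification to pH 4 and warming in toluene then pass through acid 14 and should give phenol 15 by the same protodecarboxylation.

**Further compounds**

F1 | step 5 | (3R)-3-(tert-butyldimethylsilyloxy)tetradecanal | CCCCCCCCCCC[C@H](CC=O)O[Si](C)(C)C(C)(C)C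
F2 | step 5 | methyl (9R)-9-(tert-butyldimethylsilyloxy)-7-hydroxy-3,5-dioxoicosanoate (C7 epimers) | CCCCCCCCCCC[C@H](CC(O)CC(=O)CC(=O)CC(=O)OC)O[Si](C)(C)C(C)(C)C
F3 | step 6 | 2,2-dimethyl-6-(2-oxopropyl)-4H-1,3-dioxin-4-one | CC(=O)CC1=CC(=O)OC(C)(C)O1
F4 | step 6 | 6-[(6R)-6-(tert-butyldimethylsilyloxy)-2,4-dioxoheptadecyl]-2,2-dimethyl-4H-1,3-dioxin-4-one | CCCCCCCCCCC[C@H](CC(=O)CC(=O)CC1=CC(=O)OC(C)(C)O1)O[Si](C)(C)C(C)(C)C
F5 | step 6 | 7-hydroxy-2,2-dimethyl-5-[(2R)-2-(tert-butyldimethylsilyloxy)tridecyl]-4H-1,3-benzodioxin-4-one | CCCCCCCCCCC[C@H](Cc1cc(O)cc2OC(C)(C)OC(=O)c12)O[Si](C)(C)C(C)(C)C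
F0 | step 8 | none | none
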